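Read the isomer in molar, not in percent, and build the flask up one process at a time.

all flasks: gas 65 mM (held)
- noon: substrate 0.50 M; run made earlier
- summer: substrate 2 M; run made earlier
- flask: substrate 1.0 M; time 15 d

| run | time / d | target / % | isomer of the product / % |
|---|---|---|---|
| noon | 1.67 | 45 | 19 |
| noon | 3.00 | 63 | 32 |
| noon | 5.00 | 67 | 31 |
| noon | 6.00 | 68 | 29 |
| noon | 8.00 | 66 | 33 |
| noon | 10.0 | 67 | 34 |
| noon | 12.0 | 66 | 32 |
| summer | 1.67 | 19 | 5 |
| summer | 3.00 | 42 | 8 |
| summer | 5.00 | 67 | 6 |
| summer | 6.00 | 80 | 6 |
| summer | 8.00 | 91 | 10 |
| summer | 10.0 | 94 | 6 |
| summer | 12.0 | 94 | 9 |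

(standard deviation of a reading: 1.5 percentage points)

- at the start none of the gas is in solution
- a reading or a percentage of target counts all its forms, free or not

1. the target standing at 15 d, as a percentage of the substrate charged
2. the isomer of the product standing at 15 d, as a percentage of the substrate charged

1. I began with the main step alone, substrate with gas giving target. The gas was the smaller reagent, held at 65 mM against 1.0 M of substrate, so if one gas goes with one substrate it had to be replaced 15.4 times over. Between 3.00 d and 6.00 d the summer run made target at 0.253 M d⁻¹. At that pace I reckoned the flask to need 3.95 d, shorter than its 15 d, so with this step alone I expected target at 100%.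

2. I then added the isomer as a fixed share. Over the last three readings the isomer averaged 33.0% in the noon run and 8.33% in the summer run. The noon share was larger, by a factor of 3.96, so a fixed share failed.

3. I turned those shares into molar: 165 mM at noon and 167 mM in summer. Their mean I called the isomer allowance, the molar isomer standing once a run has gone flat 166 mM. For the flask it gave 16.6% isomer. Target and isomer summed to 101% in the noon run and 100% in the summer run at 10.0 d, so I left target the remainder, 83.4%.

4. The forecast said 84% and 15.5%, slightly less isomer than mine, on the ground that “isomer is nearly constant in absolute concentration, not percentage”.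

5. The flask gave 83.8% target and 16.2% isomer, with the substrate, the limiting reagent, down to 0%.

    substrate + coupling partner → target, rate k1*[substrate]*[coupling partner]^1.5 (k = 3.99 M⁻¹·⁵ h⁻¹)
    target ⇌ isomer of the product (K = 0.601, k = 0.0314 h⁻¹)
    gas ⇌ coupling partner, rate k3*(csat - [coupling partner]) (kL = 0.301 h⁻¹)
    crystals ⇌ target, rate k4*(cs4 - [target]) while solid is left; crystals form when [target] > cs4 (solubility = 0.270 M, k = 5.66 h⁻¹)

6. The main reason for the high target in the flask was the return of isomer to target: in a run of the flask without that return, target came to 0.0117% instead of 83.8%. The allowance carried to the neighbouring flask with 2.5 M of substrate gave 6.64%, and that flask stood at 6.49% isomer.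

The data were computed from invented constants.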